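# Proposed total synthesis of (3R)-5,7-dihydroxy-6-prenyl-3-(3-geranyl-4-hydroxyphenyl)chroman-4-one (CNP0165005.1, compound 24)

## Analysis of the target

Compound 24 is an isoflavanone (3-arylchroman-4-one). Ring A is a phloroglucinol-type benzene with hydroxyls at C5 and C7 and a 3-methylbut-2-enyl (prenyl) chain at C6. Ring C is the dihydropyranone. Ring B, attached at C3, is a 4-hydroxyphenyl group with an (E)-geranyl chain at C3'. The only stereocentre is C3, of R configuration; it is benzylic and alpha to the C4 ketone, so it epimerises through the enol in base and, more slowly, in acid. The sensitive groups are three trisubstituted alkenes, three phenols and the hydrogen-bonded 5-OH/C4=O pair. The alkenes cyclise onto neighbouring phenols in strong acid, add electrophilic halogen and carbenes, and exclude hydrogenolysis. The difficulties are therefore the C6 versus C8 regiochemistry on ring A, setting and then keeping C3, and a protecting-group plan whose last step is close to neutral. The strategy rests on the fact that C3, with ring B on it, is a single carbon between C2 (the OCH2 carbon) and C4 (the carbonyl carbon). Without that carbon, O1, C2, C4 and ring A form a 4,6-dioxygenated benzofuran-3(2H)-one, so C3 can be inserted as an arylcarbene carbon into the enol double bond of that five-membered ring.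

## Retrosynthetic reasoning

**24 from 23.** Only the two O–Si bonds are cut last. A buffered desilylation is the one deprotection that touches neither the alkenes nor the enolisable C3–H, so the stereocentre is formed before it and meets no acid or base afterwards.

**23 from 22, and 22 from 20 (the C3 stereocentre).** C3 is traced back to the planar C3 of isoflavone 20. The saturated ketone 21 racemises easily, so a direct enantioselective reduction to the ketone cannot hold its configuration. The route therefore reduces one stage further, to the cis-(3R,4R) carbinol 22, with dynamic kinetic resolution: the racemisation of 21 then feeds the resolution. Oxidation of C4 under non-enolising conditions gives 23. The forward reactions must reduce a conjugated, chelated carbonyl without touching three isolated alkenes and must reoxidise without epimerisation.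

**20 from 17 and 19; 17 from 15 and 16 (the two side chains).** The C3'–geranyl and C6–prenyl bonds are cut as aryl–allyl bonds at halogen-bearing carbons. They are cut here, late, because alkenes would compete for the carbene in the ring-forming step and for the electrophilic iodine that marks C6. With both halogens in place before either chain, the iodide of 15 is coupled first and the bromide of 17 second, so the halogen identity decides the site.

**15 from 14, 14 from 13, 13 from 12 (C6–I and the change of protecting groups).** The C6–I bond is cut back to C6–H. The free, chelated 5-OH of 14 directs the electrophile to its ortho position, which only works if O7 is capped and O5 is not. All acid-labile acetals of 12 are removed in one operation, and the two unchelated phenols of 13 are then silylated. The only acidic step of the route is thus run on an achiral, alkene-free compound, and the final groups are fluoride-labile.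

**12 from 3 and 8 (key disconnection).** The C2–C3 and C3–C4 bonds are cut together. This removes C3 with ring B as a chlorocarbene and contracts ring C to the furan ring of silyl enol ether 3. The cut is made there because both bonds end at one carbon, because the other product, benzofuranone 2, is one step from a purchasable compound, and because the aryl bromide of 8 passes through unchanged as the handle for the geranyl chain. The forward reaction must add the carbene to the enol ether bond only and open the cyclopropane at its internal bond.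

**3 from 2, 2 from 1; 8 from 7, 7 from 5, 5 from 4; 19 from 18.** Enol silylation and phenol protection give 3 in two steps from 1. The diazirine 8 comes from nitrile 4 by protection, amidine formation and oxidative N–N closure. Stannane 19 is the substitution product of 18, and stannane 16 is bought.

## Alternatives that were turned down

**Alternative 1: acyl-anion addition to a ring B quinone methide.** The C3–C4 bond is cut. In the forward step a base removes the arenesulfonyl group of aldehyde A1 to give a para-quinone methide. The acyl-anion equivalent from the aldehyde and a chiral triazolium-derived carbene then adds to the exocyclic carbon, closing ring C and setting C3 to give chromanone A2. In its favour, one organocatalytic step forms the ring and the stereocentre with both terpenoid chains in place and needs no reduction–oxidation detour. On step economy at the stereocentre it is stronger than the chosen route. Against it: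
- The aldehyde of A1 has two ortho oxygens and three donor oxygens in conjugation, so it is a poor electrophile for the carbene catalyst.
- The quinone methide lacks stabilising flanking groups and has an adjacent OCH2 hydrogen, so oligomerisation or tautomerisation to a vinylphenol competes.
- A2 is an alpha-aryl ketone formed in a basic medium that can also racemise it.
- A2 still carries two MOM ethers, whose acidic removal exposes C3 and the prenyl group.
- A1 needs a fully substituted ring A aldehyde and a sulfone-bearing ring B piece.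

The chosen route instead offers a precursor made in two and three steps, and a stereocentre set by a reduction in which racemisation helps.

**Alternative 2: carbenoid insertion into the O1 methyl group.** The C2–C3 bond is cut. A chiral dirhodium tetracarboxylate (divalent rhodium) decomposes diazo ketone A3, and the carbenoid inserts into a C–H bond of the ortho methoxy group to give chromanone A4. In its favour, the conditions are neutral, so the new stereocentre is not at risk. The silyl groups of A4 allow the same fluoride end-game as the chosen route, and again there is no redox detour. On these points it equals or beats the chosen route. Against it: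
- The C–H bond is a primary one of a methyl ether, the least reactive class for insertion.
- The 5-silyloxy oxygen is as close to the carbenoid as the methoxy oxygen, which invites ylide formation and silyl shift.
- Two trisubstituted alkenes invite cyclopropanation.
- Carbenoids from aryl ketones are usually less selective than those from aryldiazoacetates.
- A3 requires a fully substituted deoxybenzoin and a diazo transfer.

The chosen route meets the same carbene–alkene conflict by ordering, with the alkenes added after the carbene step.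

**Alternative 3: ring A grown on a pyranone.** The C4a–C5 bond is cut. A magnesium alkoxide forms the extended enolate of the side chain of pyranone A5. The pyranone carbon that becomes C4a attacks the methyl ester, and tautomerisation gives isoflavone A6. In its favour, the prenyl group is at C6 by construction. There is no C6/C8 question, no iodination and no tin, and on this point it is stronger than the chosen route. Against it:
- A6 is still an isoflavone, so the same reduction and reoxidation are needed and nothing is gained at C3.
- The most acidic proton of A5 lies between the side-chain ketone and the ester, and its removal is unproductive.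
- O-acylation and alkoxide opening of the pyranone at its unsubstituted C2 compete with the C-acylation.
- A5 needs a separate, long assembly of a 3-aryl-4-pyranone with a dioxo ester chain.

The chosen route offers in its place a purchasable ring A/ring C precursor and an iodination whose regiochemistry follows a known directing effect.

Key step: step 6

Assumption: the configuration encoded at C3 is R, stannane 16 is treated as a purchasable reagent, and stannane 19 is made from geranyl bromide.

## Route

Step 1
Reactants: 1 4,6-dihydroxybenzofuran-3(2H)-one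
Product: 2 4,6-bis(methoxymethoxy)benzofuran-3(2H)-one
Conditions: MOMCl (3 equiv), i-Pr2NEt, CH2Cl2, 0 °C to rt
Reagents that add atoms: chloromethyl methyl ether, COCCl
Why: MOM protection (O-alkylation) of both phenols under an amine base; the 4-OH is only weakly hydrogen-bonded to the five-ring ketone and is capped as well, and the weak base avoids C2 alkylation and aldol self-condensation.

Step 2
Reactants: 2 4,6-bis(methoxymethoxy)benzofuran-3(2H)-one
Product: 3 3-(tert-butyldimethylsilyloxy)-4,6-bis(methoxymethoxy)benzofuran
Conditions: TBSOTf, Et3N, CH2Cl2, -78 to 0 °C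
Reagents that add atoms: tert-butyldimethylsilyl trifluoromethanesulfonate, CC(C)(C)[Si](C)(C)OS(=O)(=O)C(F)(F)F
Why: Soft enolisation and O-silylation of the ketone, favoured because it creates the aromatic benzofuran; excess amine keeps the silyl triflate from attacking the MOM acetals.

Step 3
Reactants: 4 3-bromo-4-hydroxybenzonitrile
Product: 5 3-bromo-4-(methoxymethoxy)benzonitrile
Conditions: MOMCl, i-Pr2NEt, CH2Cl2, 0 °C to rt
Reagents that add atoms: chloromethyl methyl ether, COCCl
Why: MOM protection of the acidic phenol; the group has to withstand the amide base of step 4 and the alkaline hypochlorite of step 5.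

Step 4
Reactants: 5 3-bromo-4-(methoxymethoxy)benzonitrile
Product: 7 3-bromo-4-(methoxymethoxy)benzamidinium chloride, via lithium N-silylamidinate 6 (not isolated)
Conditions: LiN(SiMe3)2, THF, 0 °C to rt; then NH4Cl, MeOH, 0 °C to rt
Reagents that add atoms: lithium bis(trimethylsilyl)amide, C[Si](C)(C)[N-][Si](C)(C)C.[Li+]; ammonium chloride, [NH4+].[Cl-]
Why: Addition of the silylamide to the nitrile gives the N,N'-disilylated lithium amidinate 6; methanolysis of the N–Si bonds and protonation by NH4Cl give the amidinium chloride without the strong acid that would cleave the aryl MOM ether.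

Step 5
Reactants: 7 3-bromo-4-(methoxymethoxy)benzamidinium chloride
Product: 8 3-[3-bromo-4-(methoxymethoxy)phenyl]-3-chloro-3H-diazirine
Conditions: aq NaOCl, LiCl, DMSO–pentane, 0 °C to rt; kept cold and dark, used at once
Reagents that add atoms: sodium hypochlorite, [Na+].[O-]Cl; lithium chloride, [Li+].[Cl-]
Why: Graham reaction: N-chlorination of the amidine, base-induced N–N ring closure and chloride exchange give the 3-aryl-3-chlorodiazirine; the MOM ether and the aryl bromide are inert to cold alkaline hypochlorite.

Step 6
Reactants: 3 3-(tert-butyldimethylsilyloxy)-4,6-bis(methoxymethoxy)benzofuran; 8 3-[3-bromo-4-(methoxymethoxy)phenyl]-3-chloro-3H-diazirine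
Product: 12 3-[3-bromo-4-(methoxymethoxy)phenyl]-5,7-bis(methoxymethoxy)-4H-chromen-4-one, via arylchlorocarbene 9 (not isolated), via chlorocyclopropane adduct 10 (not isolated), via 4-silyloxychromenylium chloride 11 (not isolated)
Conditions: 8 (3 equiv, in portions), Na2CO3, MeCN, 45 °C, dark
Reagents that add atoms: none
Why: Proposed new method: thermal loss of N2 from 8 releases the electrophilic singlet arylchlorocarbene 9, which adds in a (2+1) cycloaddition to the C2=C3 bond of 3; the chlorocyclopropane 10 then undergoes disrotatory two-electron opening of the shared C–C bond as chloride leaves, pushed by both oxygens, to give the aromatic 4-silyloxychromenylium chloride 11, and chloride attack at silicon releases chromen-4-one 12. The closest known reaction types are the Ciamician–Dennstedt-type carbon insertion of arylchlorocarbenes from chlorodiazirines into indoles, pyrroles and indenes and the dihalocarbene ring expansion of cyclic silyl enol ethers to 2-halo enones; neither has been shown on a benzofuranone enol ether. Ring C is closed by ring expansion and not by a cyclisation: the furan becomes the six-membered pyranone when the internal cyclopropane bond breaks, and the new bonds C2–C3 and C3–C4 are those made in the cyclopropanation. No stereocentre is formed because C3 ends sp2; both diastereomers of 10 should converge, since the isomer with chlorine anti to the benzofuran can ionise to an aryl- and oxygen-stabilised cation before it opens. The step needs site selectivity for the enol ether bond over ring A and the MOM oxygens, which the much higher nucleophilicity of the 2,3-dioxygenated alkene secures. It also needs cleavage of the internal cyclopropane bond, which alone gives an aromatic cation. Side-chain alkenes are absent on purpose because they would trap the carbene, and Na2CO3 removes adventitious HCl that would hydrolyse 3.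

Step 7
Reactants: 12 3-[3-bromo-4-(methoxymethoxy)phenyl]-5,7-bis(methoxymethoxy)-4H-chromen-4-one
Product: 13 3-(3-bromo-4-hydroxyphenyl)-5,7-dihydroxy-4H-chromen-4-one
Conditions: 3 M aq HCl, MeOH–THF, 55 °C
Reagents that add atoms: none
Why: Acid-catalysed transacetalisation removes all three MOM ethers; it is placed before any alkene or stereocentre exists, so acid can neither cyclise a prenyl group onto a phenol nor enolise C3.

Step 8
Reactants: 13 3-(3-bromo-4-hydroxyphenyl)-5,7-dihydroxy-4H-chromen-4-one
Product: 14 3-[3-bromo-4-(triisopropylsilyloxy)phenyl]-5-hydroxy-7-(triisopropylsilyloxy)-4H-chromen-4-one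
Conditions: TIPSCl (2.3 equiv), imidazole, DMF, 0 °C to rt
Reagents that add atoms: chlorotriisopropylsilane, CC(C)[Si](Cl)(C(C)C)C(C)C
Why: Silylation of the two unchelated phenols (7-OH and 4'-OH); the 5-OH is hydrogen-bonded to C4=O and stays free, and TIPS is preferred to TBS because the 7-O-silyl ether of an acylphenol has to last six more steps.

Step 9
Reactants: 14 3-[3-bromo-4-(triisopropylsilyloxy)phenyl]-5-hydroxy-7-(triisopropylsilyloxy)-4H-chromen-4-one
Product: 15 3-[3-bromo-4-(triisopropylsilyloxy)phenyl]-5-hydroxy-6-iodo-7-(triisopropylsilyloxy)-4H-chromen-4-one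
Conditions: BnMe3N·ICl2, CaCO3, CH2Cl2–MeOH, rt
Reagents that add atoms: benzyltrimethylammonium dichloroiodate, C[N+](C)(C)Cc1ccccc1.Cl[I-]Cl
Why: Electrophilic aromatic iodination ortho to the free 5-OH, the regiochemistry known for 5-hydroxy-7-O-substituted flavones and isoflavones (C8 is attacked only when O5 is capped); ring B has no free phenol and is deactivated by bromine, and CaCO3 removes the HCl formed.

Step 10
Reactants: 15 3-[3-bromo-4-(triisopropylsilyloxy)phenyl]-5-hydroxy-6-iodo-7-(triisopropylsilyloxy)-4H-chromen-4-one; 16 tributyl(3-methylbut-2-en-1-yl)stannane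
Product: 17 3-[3-bromo-4-(triisopropylsilyloxy)phenyl]-5-hydroxy-6-(3-methylbut-2-en-1-yl)-7-(triisopropylsilyloxy)-4H-chromen-4-one
Conditions: Pd(PPh3)4 (zerovalent palladium, cat.), DMF, 80 °C
Reagents that add atoms: none
Why: Stille coupling: oxidative addition at C–I is much faster than at the aryl C–Br, which is kept for step 12, and reductive elimination at the unsubstituted CH2 terminus of the prenyl(aryl)palladium intermediate gives the linear prenyl group; the chelated 5-OH is tolerated.

Step 11
Reactants: 18 geranyl bromide
Product: 19 tributyl[(2E)-3,7-dimethylocta-2,6-dien-1-yl]stannane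
Conditions: Bu3SnH, LiN(i-Pr)2, THF, 0 °C; then 18, -78 °C to rt
Reagents that add atoms: tributyltin hydride, CCCC[SnH](CCCC)CCCC
Why: SN2 displacement of the primary allylic bromide by Bu3SnLi at the CH2 carbon; the E alkene of 18 is not involved.

Step 12
Reactants: 17 3-[3-bromo-4-(triisopropylsilyloxy)phenyl]-5-hydroxy-6-(3-methylbut-2-en-1-yl)-7-(triisopropylsilyloxy)-4H-chromen-4-one; 19 tributyl[(2E)-3,7-dimethylocta-2,6-dien-1-yl]stannane
Product: 20 3-{3-[(2E)-3,7-dimethylocta-2,6-dien-1-yl]-4-(triisopropylsilyloxy)phenyl}-5-hydroxy-6-(3-methylbut-2-en-1-yl)-7-(triisopropylsilyloxy)-4H-chromen-4-one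
Conditions: Pd(P(t-Bu)3)2 (zerovalent palladium, cat.), dioxane, 90 °C
Reagents that add atoms: none
Why: Stille coupling at the remaining aryl bromide, with a bulky electron-rich phosphine that speeds oxidative addition next to the silyloxy group; linear attachment and E geometry should be kept because isomerisation would need a tertiary sigma-allyl palladium species.

Step 13
Reactants: 20 3-{3-[(2E)-3,7-dimethylocta-2,6-dien-1-yl]-4-(triisopropylsilyloxy)phenyl}-5-hydroxy-6-(3-methylbut-2-en-1-yl)-7-(triisopropylsilyloxy)-4H-chromen-4-one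
Product: 22 (3R,4R)-3-{3-[(2E)-3,7-dimethylocta-2,6-dien-1-yl]-4-(triisopropylsilyloxy)phenyl}-6-(3-methylbut-2-en-1-yl)-7-(triisopropylsilyloxy)-3,4-dihydro-2H-chromene-4,5-diol (cis), via racemic isoflavanone 21 (not isolated)
Conditions: RuCl[(R,R)-TsDPEN](p-cymene) (divalent ruthenium, cat.), HCO2H/Et3N (1:2), DMF, 40 °C
Reagents that add atoms: none
Why: Noyori–Ikariya asymmetric transfer hydrogenation with dynamic kinetic resolution, a known reaction of isoflavones and other 3-substituted chromones: hydride first adds to C2 to give racemic 21, whose C3 epimerises through the enol in the amine-rich medium. The (R,R) catalyst delivers hydride to C4 to give the 4R carbinol and reduces fastest the enantiomer whose aryl group is anti to the incoming hydride, so C3 is set as R in the cis-(3R,4R) product. Isolated alkenes are inert to the ruthenium hydride, and the excess amine protects the acid-labile carbinol.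

Step 14
Reactants: 22 (3R,4R)-3-{3-[(2E)-3,7-dimethylocta-2,6-dien-1-yl]-4-(triisopropylsilyloxy)phenyl}-6-(3-methylbut-2-en-1-yl)-7-(triisopropylsilyloxy)-3,4-dihydro-2H-chromene-4,5-diol
Product: 23 (3R)-3-{3-[(2E)-3,7-dimethylocta-2,6-dien-1-yl]-4-(triisopropylsilyloxy)phenyl}-5-hydroxy-6-(3-methylbut-2-en-1-yl)-7-(triisopropylsilyloxy)chroman-4-one
Conditions: Dess–Martin periodinane, NaHCO3, CH2Cl2, 0 °C
Reagents that add atoms: none
Why: Dess–Martin oxidation of the benzylic carbinol under buffered, base-free conditions that do not enolise the new alpha-aryl ketone, so the R configuration at C3 is carried over; the 5-OH is shielded by both neighbours and becomes chelated to the new ketone.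

Step 15
Reactants: 23 (3R)-3-{3-[(2E)-3,7-dimethylocta-2,6-dien-1-yl]-4-(triisopropylsilyloxy)phenyl}-5-hydroxy-6-(3-methylbut-2-en-1-yl)-7-(triisopropylsilyloxy)chroman-4-one
Product: 24 (3R)-3-{3-[(2E)-3,7-dimethylocta-2,6-dien-1-yl]-4-hydroxyphenyl}-5,7-dihydroxy-6-(3-methylbut-2-en-1-yl)chroman-4-one
Conditions: Bu4NF, AcOH (1:1.2), THF, 0 °C
Reagents that add atoms: none
Why: Fluoride cleavage of both aryl silyl ethers; buffering with acetic acid keeps the medium close to neutral, so C3 is not enolised and the prenyl and geranyl groups do not cyclise onto the phenols.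

## Compound list

1 | 4,6-dihydroxybenzofuran-3(2H)-one | O=C1COc2cc(O)cc(O)c12 | starting material
2 | 4,6-bis(methoxymethoxy)benzofuran-3(2H)-one | COCOc1cc(OCOC)c2C(=O)COc2c1 | intermediate
3 | 3-(tert-butyldimethylsilyloxy)-4,6-bis(methoxymethoxy)benzofuran | COCOc1cc(OCOC)c2c(O[Si](C)(C)C(C)(C)C)coc2c1 | intermediate
4 | 3-bromo-4-hydroxybenzonitrile | N#Cc1ccc(O)c(Br)c1 | starting material
5 | 3-bromo-4-(methoxymethoxy)benzonitrile | COCOc1ccc(C#N)cc1Br | intermediate
6 | lithium N,N'-bis(trimethylsilyl)-3-bromo-4-(methoxymethoxy)benzamidinate (not isolated) | COCOc1ccc(C(=N[Si](C)(C)C)[N-][Si](C)(C)C)cc1Br.[Li+] | intermediate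
7 | 3-bromo-4-(methoxymethoxy)benzamidinium chloride | COCOc1ccc(C(=N)N)cc1Br.Cl | intermediate
8 | 3-[3-bromo-4-(methoxymethoxy)phenyl]-3-chloro-3H-diazirine | COCOc1ccc(C2(Cl)N=N2)cc1Br | intermediate
9 | [3-bromo-4-(methoxymethoxy)phenyl]chlorocarbene (not isolated) | COCOc1ccc([C]Cl)cc1Br | intermediate
10 | 1-[3-bromo-4-(methoxymethoxy)phenyl]-6b-(tert-butyldimethylsilyloxy)-1-chloro-4,6-bis(methoxymethoxy)-1a,6b-dihydro-1H-cyclopropa[b]benzofuran, racemic mixture of diastereomers at the chlorine-bearing carbon (not isolated) | COCOc1cc(OCOC)c2c(c1)OC1C(Cl)(c3ccc(OCOC)c(Br)c3)C21O[Si](C)(C)C(C)(C)C | intermediate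
11 | 3-[3-bromo-4-(methoxymethoxy)phenyl]-4-(tert-butyldimethylsilyloxy)-5,7-bis(methoxymethoxy)chromenylium chloride (not isolated) | COCOc1cc(OCOC)c2c(O[Si](C)(C)C(C)(C)C)c(-c3ccc(OCOC)c(Br)c3)c[o+]c2c1.[Cl-] | intermediate
12 | 3-[3-bromo-4-(methoxymethoxy)phenyl]-5,7-bis(methoxymethoxy)-4H-chromen-4-one | COCOc1ccc(-c2coc3cc(OCOC)cc(OCOC)c3c2=O)cc1Br | intermediate
13 | 3-(3-bromo-4-hydroxyphenyl)-5,7-dihydroxy-4H-chromen-4-one | O=c1c(-c2ccc(O)c(Br)c2)coc2cc(O)cc(O)c12 | intermediate
14 | 3-[3-bromo-4-(triisopropylsilyloxy)phenyl]-5-hydroxy-7-(triisopropylsilyloxy)-4H-chromen-4-one | O=c1c(-c2ccc(O[Si](C(C)C)(C(C)C)C(C)C)c(Br)c2)coc2cc(O[Si](C(C)C)(C(C)C)C(C)C)cc(O)c12 | intermediate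
15 | 3-[3-bromo-4-(triisopropylsilyloxy)phenyl]-5-hydroxy-6-iodo-7-(triisopropylsilyloxy)-4H-chromen-4-one | O=c1c(-c2ccc(O[Si](C(C)C)(C(C)C)C(C)C)c(Br)c2)coc2cc(O[Si](C(C)C)(C(C)C)C(C)C)c(I)c(O)c12 | intermediate
16 | tributyl(3-methylbut-2-en-1-yl)stannane | CCCC[Sn](CCCC)(CCCC)CC=C(C)C | starting material
17 | 3-[3-bromo-4-(triisopropylsilyloxy)phenyl]-5-hydroxy-6-(3-methylbut-2-en-1-yl)-7-(triisopropylsilyloxy)-4H-chromen-4-one | O=c1c(-c2ccc(O[Si](C(C)C)(C(C)C)C(C)C)c(Br)c2)coc2cc(O[Si](C(C)C)(C(C)C)C(C)C)c(CC=C(C)C)c(O)c12 | intermediate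
18 | geranyl bromide, (2E)-1-bromo-3,7-dimethylocta-2,6-diene | CC(C)=CCC/C(C)=C/CBr | starting material
19 | tributyl[(2E)-3,7-dimethylocta-2,6-dien-1-yl]stannane | CC(C)=CCC/C(C)=C/C[Sn](CCCC)(CCCC)CCCC | intermediate
20 | 3-{3-[(2E)-3,7-dimethylocta-2,6-dien-1-yl]-4-(triisopropylsilyloxy)phenyl}-5-hydroxy-6-(3-methylbut-2-en-1-yl)-7-(triisopropylsilyloxy)-4H-chromen-4-one | CC(C)=CCC/C(C)=C/Cc1cc(-c2coc3cc(O[Si](C(C)C)(C(C)C)C(C)C)c(CC=C(C)C)c(O)c3c2=O)ccc1O[Si](C(C)C)(C(C)C)C(C)C | intermediate
21 | racemic 3-{3-[(2E)-3,7-dimethylocta-2,6-dien-1-yl]-4-(triisopropylsilyloxy)phenyl}-5-hydroxy-6-(3-methylbut-2-en-1-yl)-7-(triisopropylsilyloxy)chroman-4-one (not isolated) | CC(C)=CCC/C(C)=C/Cc1cc(C2COc3cc(O[Si](C(C)C)(C(C)C)C(C)C)c(CC=C(C)C)c(O)c3C2=O)ccc1O[Si](C(C)C)(C(C)C)C(C)C | intermediate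
22 | (3R,4R)-3-{3-[(2E)-3,7-dimethylocta-2,6-dien-1-yl]-4-(triisopropylsilyloxy)phenyl}-6-(3-methylbut-2-en-1-yl)-7-(triisopropylsilyloxy)-3,4-dihydro-2H-chromene-4,5-diol (cis) | CC(C)=CCC/C(C)=C/Cc1cc([C@@H]2COc3cc(O[Si](C(C)C)(C(C)C)C(C)C)c(CC=C(C)C)c(O)c3[C@@H]2O)ccc1O[Si](C(C)C)(C(C)C)C(C)C | intermediate
23 | (3R)-3-{3-[(2E)-3,7-dimethylocta-2,6-dien-1-yl]-4-(triisopropylsilyloxy)phenyl}-5-hydroxy-6-(3-methylbut-2-en-1-yl)-7-(triisopropylsilyloxy)chroman-4-one | CC(C)=CCC/C(C)=C/Cc1cc([C@@H]2COc3cc(O[Si](C(C)C)(C(C)C)C(C)C)c(CC=C(C)C)c(O)c3C2=O)ccc1O[Si](C(C)C)(C(C)C)C(C)C | intermediate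
24 | (3R)-3-{3-[(2E)-3,7-dimethylocta-2,6-dien-1-yl]-4-hydroxyphenyl}-5,7-dihydroxy-6-(3-methylbut-2-en-1-yl)chroman-4-one (CNP0165005.1) | CC(C)=CCC/C(C)=C/Cc1cc([C@@H]2COc3cc(O)c(CC=C(C)C)c(O)c3C2=O)ccc1O | target

## Step count and least certain steps

Total: 15 steps. Longest linear sequence: 12 steps, from 4 through 5, 7, 8, 12, 13, 14, 15, 17, 20, 22 and 23 to 24 (steps 3–10 and 12–15).

**Step 6 (key step, bears the label "Proposed new method:").** The most likely failure is that the carbene is used up by dimerisation or azine formation, or by attack on ring A or the MOM oxygens, before it finds the enol ether. Hydrolysis of 3, or a cyclopropane that does not open, are the other possibilities. The fallback uses known chemistry and sets out from 3. Dibromocarbene (CHBr3, KOt-Bu, pentane, -20 °C to rt), in the classical dihalocarbene ring expansion of a cyclic silyl enol ether, should give 3-bromo-5,7-bis(methoxymethoxy)-4H-chromen-4-one F1. Ring B is then attached by Suzuki–Miyaura coupling (Pd(PPh3)4, Na2CO3, DME–H2O, 70 °C) with [3-bromo-4-(methoxymethoxy)phenyl]boronic acid F3. F3 is made from purchased 2-bromo-4-iodophenol by way of 2-bromo-4-iodo-1-(methoxymethoxy)benzene F2 (MOMCl, i-Pr2NEt; then i-PrMgCl·LiCl, -20 °C, B(OMe)3, NH4Cl work-up). The electron-poor C3–Br of F1 should undergo oxidative addition ahead of the electron-rich aryl C–Br. The fallback rejoins the route at 12.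

**Step 13 (transfer hydrogenation).** The reduction may stall at racemic 21 because the chelated, electron-rich ketone is reduced slowly. The very electron-rich C4 carbinol may also ionise and dehydrate, or selectivity may be low if reduction outruns racemisation. The fallback sets out from 20. Conjugate reduction with LiBH(s-Bu)3 (2.2 equiv, THF, -78 °C) and trapping with Me3SiCl should give 3-{3-[(2E)-3,7-dimethylocta-2,6-dien-1-yl]-4-(triisopropylsilyloxy)phenyl}-6-(3-methylbut-2-en-1-yl)-7-(triisopropylsilyloxy)-4,5-bis(trimethylsilyloxy)-2H-chromene F4. Enantioselective protonation of this silyl enol ether follows, with a BINOL-derived chiral N-triflyl thiophosphoramide as catalyst and phenol as proton source in toluene. This is the known protonation of silyl enol ethers of 2-aryl cyclic ketones. It should give 23 directly, the 5-O-silyl group being lost on work-up. The fallback rejoins the route at 23 and bypasses step 14.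

**Step 10 (prenyl coupling).** Oxidative addition at the doubly flanked C6–I may be slow enough for insertion at C3'–Br to compete. Allyl transfer through the substituted terminus would give the 1,1-dimethylallyl isomer, and protodeiodination is possible. The fallback reverses the polarity and sets out from 15. Miyaura borylation at the iodide (B2pin2, PdCl2(dppf), KOAc, dioxane, 80 °C) should give 3-[3-bromo-4-(triisopropylsilyloxy)phenyl]-5-hydroxy-6-(4,4,5,5-tetramethyl-1,3,2-dioxaborolan-2-yl)-7-(triisopropylsilyloxy)-4H-chromen-4-one F5. Palladium-catalysed allyl–aryl coupling with prenyl bromide (Pd2(dba)3, K2CO3, toluene, 60 °C) then delivers the aryl group to the unhindered CH2 end of the prenylpalladium intermediate. The fallback rejoins the route at 17.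

**Step 14 (oxidation).** Acetic acid from the oxidant may ionise the ortho-hydroxylated C4 carbinol, and dehydration to the isoflav-3-ene would destroy C3. The hypervalent iodine reagent may also attack the free 5-OH. The fallback sets out from 20 and hides the phenol.
- The 5-OH is capped (KN(SiMe3)2, MOMCl, THF, -78 to 0 °C) to give 3-{3-[(2E)-3,7-dimethylocta-2,6-dien-1-yl]-4-(triisopropylsilyloxy)phenyl}-5-(methoxymethoxy)-6-(3-methylbut-2-en-1-yl)-7-(triisopropylsilyloxy)-4H-chromen-4-one F6.
- Transfer hydrogenation as in step 13 gives (3R,4R)-3-{3-[(2E)-3,7-dimethylocta-2,6-dien-1-yl]-4-(triisopropylsilyloxy)phenyl}-5-(methoxymethoxy)-6-(3-methylbut-2-en-1-yl)-7-(triisopropylsilyloxy)chroman-4-ol F7.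
- Dess–Martin oxidation gives (3R)-3-{3-[(2E)-3,7-dimethylocta-2,6-dien-1-yl]-4-(triisopropylsilyloxy)phenyl}-5-(methoxymethoxy)-6-(3-methylbut-2-en-1-yl)-7-(triisopropylsilyloxy)chroman-4-one F8.
- Chelation-assisted removal of the peri MOM group with MgBr2·OEt2 (Et2O–CH2Cl2, rt) rejoins the route at 23.

## Further compounds

F1 | step 6 | 3-bromo-5,7-bis(methoxymethoxy)-4H-chromen-4-one | COCOc1cc(OCOC)c2c(c1)occ(Br)c2=O
F2 | step 6 | 2-bromo-4-iodo-1-(methoxymethoxy)benzene | COCOc1ccc(I)cc1Br
F3 | step 6 | [3-bromo-4-(methoxymethoxy)phenyl]boronic acid | COCOc1ccc(B(O)O)cc1Br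
F4 | step 13 | 3-{3-[(2E)-3,7-dimethylocta-2,6-dien-1-yl]-4-(triisopropylsilyloxy)phenyl}-6-(3-methylbut-2-en-1-yl)-7-(triisopropylsilyloxy)-4,5-bis(trimethylsilyloxy)-2H-chromene | CC(C)=CCC/C(C)=C/Cc1cc(C2=C(O[Si](C)(C)C)c3c(O[Si](C)(C)C)c(CC=C(C)C)c(O[Si](C(C)C)(C(C)C)C(C)C)cc3OC2)ccc1O[Si](C(C)C)(C(C)C)C(C)C
F5 | step 10 | 3-[3-bromo-4-(triisopropylsilyloxy)phenyl]-5-hydroxy-6-(4,4,5,5-tetramethyl-1,3,2-dioxaborolan-2-yl)-7-(triisopropylsilyloxy)-4H-chromen-4-one | O=c1c(-c2ccc(O[Si](C(C)C)(C(C)C)C(C)C)c(Br)c2)coc2cc(O[Si](C(C)C)(C(C)C)C(C)C)c(B3OC(C)(C)C(C)(C)O3)c(O)c12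
F6 | step 14 | 3-{3-[(2E)-3,7-dimethylocta-2,6-dien-1-yl]-4-(triisopropylsilyloxy)phenyl}-5-(methoxymethoxy)-6-(3-methylbut-2-en-1-yl)-7-(triisopropylsilyloxy)-4H-chromen-4-one | CC(C)=CCC/C(C)=C/Cc1cc(-c2coc3cc(O[Si](C(C)C)(C(C)C)C(C)C)c(CC=C(C)C)c(OCOC)c3c2=O)ccc1O[Si](C(C)C)(C(C)C)C(C)C
F7 | step 14 | (3R,4R)-3-{3-[(2E)-3,7-dimethylocta-2,6-dien-1-yl]-4-(triisopropylsilyloxy)phenyl}-5-(methoxymethoxy)-6-(3-methylbut-2-en-1-yl)-7-(triisopropylsilyloxy)chroman-4-ol | CC(C)=CCC/C(C)=C/Cc1cc([C@@H]2COc3cc(O[Si](C(C)C)(C(C)C)C(C)C)c(CC=C(C)C)c(OCOC)c3[C@@H]2O)ccc1O[Si](C(C)C)(C(C)C)C(C)C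
F8 | step 14 | (3R)-3-{3-[(2E)-3,7-dimethylocta-2,6-dien-1-yl]-4-(triisopropylsilyloxy)phenyl}-5-(methoxymethoxy)-6-(3-methylbut-2-en-1-yl)-7-(triisopropylsilyloxy)chroman-4-one | CC(C)=CCC/C(C)=C/Cc1cc([C@@H]2COc3cc(O[Si](C(C)C)(C(C)C)C(C)C)c(CC=C(C)C)c(OCOC)c3C2=O)ccc1O[Si](C(C)C)(C(C)C)C(C)C
A1 | alternative 1 | 6-{2-[3-((2E)-3,7-dimethylocta-2,6-dien-1-yl)-4-hydroxyphenyl]-2-(4-methylphenylsulfonyl)ethoxy}-2,4-bis(methoxymethoxy)-3-(3-methylbut-2-en-1-yl)benzaldehyde | CC(C)=CCC/C(C)=C/Cc1cc(C(COc2cc(OCOC)c(CC=C(C)C)c(OCOC)c2C=O)S(=O)(=O)c2ccc(C)cc2)ccc1O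
A2 | alternative 1 | (R)-3-(3-geranyl-4-hydroxyphenyl)-5,7-bis(methoxymethoxy)-6-prenylchroman-4-one | CC(C)=CCC/C(C)=C/Cc1cc([C@@H]2COc3cc(OCOC)c(CC=C(C)C)c(OCOC)c3C2=O)ccc1O
A3 | alternative 2 | 1-[2,4-bis(tert-butyldimethylsilyloxy)-6-methoxy-3-(3-methylbut-2-en-1-yl)phenyl]-2-diazo-2-{3-[(2E)-3,7-dimethylocta-2,6-dien-1-yl]-4-(tert-butyldimethylsilyloxy)phenyl}ethanone | CC(C)=CCC/C(C)=C/Cc1cc(C(=[N+]=[N-])C(=O)c2c(OC)cc(O[Si](C)(C)C(C)(C)C)c(CC=C(C)C)c2O[Si](C)(C)C(C)(C)C)ccc1O[Si](C)(C)C(C)(C)C
A4 | alternative 2 | (R)-5,7-bis(tert-butyldimethylsilyloxy)-6-prenyl-3-[3-geranyl-4-(tert-butyldimethylsilyloxy)phenyl]chroman-4-one | CC(C)=CCC/C(C)=C/Cc1cc([C@@H]2COc3cc(O[Si](C)(C)C(C)(C)C)c(CC=C(C)C)c(O[Si](C)(C)C(C)(C)C)c3C2=O)ccc1O[Si](C)(C)C(C)(C)C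
A5 | alternative 3 | methyl 2-(3-methylbut-2-en-1-yl)-3-oxo-4-{5-[3-((2E)-3,7-dimethylocta-2,6-dien-1-yl)-4-(methoxymethoxy)phenyl]-4-oxo-4H-pyran-2-yl}butanoate | CC(C)=CCC/C(C)=C/Cc1cc(-c2coc(CC(=O)C(CC=C(C)C)C(=O)OC)cc2=O)ccc1OCOC
A6 | alternative 3 | 5,7-dihydroxy-6-prenyl-3-[3-geranyl-4-(methoxymethoxy)phenyl]chromen-4-one | CC(C)=CCC/C(C)=C/Cc1cc(-c2coc3cc(O)c(CC=C(C)C)c(O)c3c2=O)ccc1OCOC
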